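## Structural features

The target is a chroman-4-one: a benzene ring fused through C4a and C8a to a dihydropyranone ring (O1, C2, C3, C4). Every benzene position is substituted: hydroxyl on C5, 3-methylbut-2-enyl (prenyl) on C6, methoxy on C7 and a 2-carboxy-1-phenylethyl chain on C8. C2 and C3 are adjacent stereocentres, each carrying a methyl group. Reading the SMILES gives 2S,3R with the two methyls cis, and R at the benzylic carbon on C8, which has no direct bond to the ring centres. The cis arrangement is the less stable one, because C3 is alpha to the C4 ketone and beta to O1, so base can epimerise it by enolisation or by ring opening and re-closure. The prenyl alkene next to the C5 hydroxyl is sensitive to acid and to hydrogenation. The free acid and phenol would both trap a carbene. The real difficulty is twofold: placing six different substituents around one benzene ring, where O1 and O5 both flank the ketone and must be told apart, and creating the cis-2,3-dimethyl unit as one enantiomer without ever equilibrating it. The key step uses the fact that C2 is an ether carbon with one hydrogen and C3 is the alpha carbon of the C4 ketone: a carbene at C3 inserts into an O–CH2 bond of an ethoxy group on C8a, forming C2–C3 and closing the pyranone ring. That CH2 is prochiral before the step, so the configuration at C2 comes from a choice between two diastereotopic hydrogens and not from retention at an existing centre.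

## Logic of the disconnections

Coumarin numbering is used for 3, 6–9 and 11. Coumarin C4a, C5, C6, C7, C8, C8a and O1 become chromanone C8, C7, C6, C5, C4a, C8a and O1.

18 to 17: the O5–Si bond is cut last. The free phenol must not be present earlier, because it would trap the carbene, interfere with enolate chemistry and invite cyclisation onto the prenyl group. Nothing skeletal is gained, but the last step becomes base-free. The forward step needs buffered fluoride so that C3 does not epimerise.

17 to 16: the carboxyl O–allyl bond is cut. An allyl ester is released by zerovalent palladium at room temperature to a non-basic acceptor, whereas a methyl ester would need hydroxide or a hot tin hydroxide next to the epimerisable centre. The gain is an acid that stays masked through the carbene step. The forward step needs an acceptor that is not basic.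

16 to 15: the C2–C3 bond is cut. This removes the pyranone ring and both ring stereocentres and leaves an aryl diazo ketone flanked by an ethoxy group and a silyloxy group. The forward step must select one diastereotopic O–CH2 hydrogen, deliver the cis isomer and outrun 1,2-hydride shift. It also requires an O5 substituent with no C–H next to oxygen, which rules out benzyl, methoxymethyl or methyl ethers.

15 to 13 (through 14): the C3=N2 bond is cut, since a diazo ketone cannot be carried through earlier steps. The gain is a plain ethyl ketone. The forward step runs through a ketone enolate. That excludes an acetate on O5, which would shift to carbon (Baker–Venkataraman). It also excludes a free O5 hydroxyl, which would close onto the trifluoroacetyl group as a cyclic hemiketal. A silyl ether tolerates the enolate and also satisfies the carbene step.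

13 to 11 (through 12): the O1–ethyl bond and the ester C–O bond are both traced back to one lactone. In 11 the lactone masks O1, which distinguishes it from O5 on the other side of the ketone, and it protects the acid at the same time. The forward step needs an alkoxide opening that spares the aryl silyl ether.

11 to 9 and 10: the C4–phenyl bond is cut. Asymmetric conjugate arylation of a coumarin is an established catalytic route to this benzylic centre. The gain is a flat, achiral coumarin. The forward step must work on a hindered, electron-rich acceptor with ligand-controlled face selection.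

9 to 8 to 7: the O7–Si and O5–CH3 bonds are cut. The 7-hydroxyl is hydrogen-bonded to the C8 ketone and the 5-hydroxyl is not, so the two oxygens react in a fixed order without any temporary protecting group. The forward steps rely on that difference in nucleophilicity.

7 to 6 to 3 and 5 (5 from 4): the C6–CH2 bond of the prenyl group is cut by a [3,3] shift back to a tertiary allyl ether on O5, and then the O5–C bond is cut. Only C6 is open to an ether on O5, so the regiochemistry is structural. The forward steps need O-allylation at the non-chelated hydroxyl and a rearrangement without acid.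

3 to 1 and 2: the C8–acyl bond is cut. C8 is the most nucleophilic carbon of a 5,7-dihydroxycoumarin, and the new ketone is what differentiates the two hydroxyls in the steps above. The forward step needs C8 over C6 selectivity.

## Other disconnections considered

Alternative 1: The cut removes three benzene bonds (C7–C8, C8a–C4a, C6–C7). In the forward direction 3-ethoxy-4-(3-methylbut-2-enyl)cyclobut-2-en-1-one A2 and the chiral siloxyalkyne A3 are heated, and ring opening, [2+2] addition, a second ring opening and 6π closure (Danheiser benzannulation) give the phenol A1.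
- In favour: the substitution pattern follows from the connectivity of two fragments and not from directing effects. On this point it is better than the chosen plan, which depends on site selectivity in steps 1, 3 and 5. The cascade needs no catalyst and is mechanistically robust, which is at least equal.
- Against: in A1 the ethyl ether sits on the carbon that becomes C5, which is a free hydroxyl in the target, while O1 carries the silyl group. The ethyl group therefore cannot become C2 and has to be cleaved late, next to a prenyl group. C4a is still unsubstituted, so the acyl group, the pyranone ring and both ring stereocentres remain to be made. The side chain is at the alcohol level and needs two oxidations. A3 with its propargylic stereocentre is a multi-step fragment.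
- Comparison: the arene assembly is more elegant, but the stereochemical problem that step 10 solves in 16 is left untouched and the step count is clearly higher.

Alternative 2: The cut removes O1–C8a and C4–C4a together. In the forward direction fluoride triggers elimination from the ortho-silylaryl triflate A5, the acid A6 inserts across the new triple bond with its oxygen on C8a and its acyl carbon on C4a, and the phenoxide displaces methoxide to give the chromone A4.
- In favour: two bonds to the arene and the ring form in one flask, and the benzyloxy group should direct oxygen to C8a. A4 has no epimerisable centre and can be stored and purified freely, which is better than 16. Syn hydrogenation of C2=C3 would give the cis relation by itself, which is equal or better for relative configuration.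
- Against: the absolute configuration at C2 and C3 must come from face-selective reduction of a tetrasubstituted, electron-rich alkene with only a remote stereocentre to guide it, and no dependable asymmetric method exists for this. Hydride conjugate reduction would favour the trans isomer on protonation. C6 still lacks the prenyl group, which would have to be added to an epimerisable cis-chromanone. A5 is a long fragment.
- Comparison: ring formation is the equal of step 10, stereocontrol is weaker and the sequence is longer.

Alternative 3: The cut removes C4–C4a. In the forward direction iodine–lithium exchange on the aryl iodide A8 and attack of the lithiated carbon on the tethered N-methoxy-N-methylamide (Parham-type cyclisation) give the chromanone A7.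
- In favour: both ring stereocentres come from an enantiopure four-carbon unit, so absolute and relative configuration do not depend on catalyst and substrate matching. This is better than the chosen plan in certainty of configuration. The ketone forms at low temperature and is released on mild quench.
- Against: the O1–C2 ether must be made by substitution at a secondary carbinol beta to a carbonyl using a phenol with two ortho substituents, where elimination is expected to dominate. The beta-aryloxy amide has an acidic alpha hydrogen facing t-BuLi, so epimerisation at C3 or expulsion of the phenoxide threatens. The side-chain methyl ester competes for the organolithium. The methoxymethyl group needs acid next to a prenyl group, and the methyl ester needs a basic hydrolysis of the cis-chromanone.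
- Comparison: the step count is about equal if the etherification works. Each plan has a different weak point: catalyst-dependent stereocontrol in step 10 versus a doubtful ether synthesis and strongly basic closure here. The end-game of the chosen plan is milder.

Key step: step 10

Assumption: the facial sense of the two catalyst-controlled steps (7 and 10) is assigned by analogy with simpler substrates; if either ran in the opposite sense, the enantiomeric ligand would be used with no other change to the route.

## Steps

Step 1
Reactants: 1 5,7-dihydroxycoumarin; 2 propanoyl chloride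
Product: 3 5,7-dihydroxy-8-propanoylcoumarin
Conditions: AlCl3 (4 equiv), PhNO2–ClCH2CH2Cl, 75 °C; aq. HCl work-up
Reagents that add atoms: none
Why: Friedel–Crafts acylation; C8, between O1 and the 7-hydroxyl, is the most nucleophilic carbon of 5,7-dihydroxycoumarins and the product is held as an aluminium chelate of the 7-phenoxide and the new ketone, while the lactone and C3=C4 are inert.

Step 2
Reactants: 4 2-methylbut-3-en-2-ol
Product: 5 tert-butyl 2-methylbut-3-en-2-yl carbonate
Conditions: n-BuLi, THF, −78 °C; Boc2O, −78 °C → rt
Reagents that add atoms: di-tert-butyl dicarbonate, CC(C)(C)OC(=O)OC(=O)OC(C)(C)C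
Why: O-acylation of the lithium alkoxide of a tertiary allylic alcohol; the carbonate is the ionisable partner for the palladium allylation.

Step 3
Reactants: 3 5,7-dihydroxy-8-propanoylcoumarin; 5 tert-butyl 2-methylbut-3-en-2-yl carbonate
Product: 6 7-hydroxy-5-(2-methylbut-3-en-2-yloxy)-8-propanoylcoumarin
Conditions: Pd(PPh3)4 (5 mol %), THF, 0 °C
Reagents that add atoms: none
Why: Tsuji–Trost O-allylation; zerovalent palladium ionises 5 with loss of CO2, the tert-butoxide formed deprotonates the free 5-hydroxyl and the phenoxide attacks the more substituted allyl terminus under kinetic control at low temperature, while the 7-hydroxyl is tied up in a hydrogen bond to the C8 ketone and is the weaker nucleophile.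

Step 4
Reactants: 6 7-hydroxy-5-(2-methylbut-3-en-2-yloxy)-8-propanoylcoumarin
Product: 7 5,7-dihydroxy-6-(3-methylbut-2-enyl)-8-propanoylcoumarin
Conditions: PhNEt2, 130 °C
Reagents that add atoms: none
Why: aromatic Claisen rearrangement; of the two positions ortho to O5 only C6 carries hydrogen (C4a is a fusion atom) and the para position C8 is blocked by the acyl group, so the [3,3] shift followed by enolisation can deliver the prenyl group only to C6, and the amine solvent suppresses acid-promoted loss of the allyl group.

Step 5
Reactants: 7 5,7-dihydroxy-6-(3-methylbut-2-enyl)-8-propanoylcoumarin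
Product: 8 7-hydroxy-5-methoxy-6-(3-methylbut-2-enyl)-8-propanoylcoumarin
Conditions: MeI (1.1 equiv), K2CO3, acetone, rt
Reagents that add atoms: iodomethane, CI
Why: Williamson etherification; the non-chelated 5-hydroxyl is alkylated while the 7-hydroxyl, hydrogen-bonded to the ketone and flanked by two ortho substituents, should remain.

Step 6
Reactants: 8 7-hydroxy-5-methoxy-6-(3-methylbut-2-enyl)-8-propanoylcoumarin
Product: 9 5-methoxy-6-(3-methylbut-2-enyl)-8-propanoyl-7-(triisopropylsilyloxy)coumarin
Conditions: i-Pr3SiOTf, 2,6-lutidine, CH2Cl2, 0 °C → rt
Reagents that add atoms: triisopropylsilyl trifluoromethanesulfonate, CC(C)[Si](OS(=O)(=O)C(F)(F)F)(C(C)C)C(C)C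
Why: O-silylation with a silyl triflate, reactive enough for a hindered chelated phenol; the bulky silyl ether has no C–H next to oxygen, resists alkoxide and amide bases better than smaller silyl groups and leaves with fluoride.

Step 7
Reactants: 9 5-methoxy-6-(3-methylbut-2-enyl)-8-propanoyl-7-(triisopropylsilyloxy)coumarin; 10 phenylboronic acid
Product: 11 (R)-5-methoxy-6-(3-methylbut-2-enyl)-4-phenyl-8-propanoyl-7-(triisopropylsilyloxy)chroman-2-one
Conditions: Rh(acac)(C2H4)2 (3 mol %), (R)-SEGPHOS (3.3 mol %), dioxane–H2O (10:1), 60 °C, boronic acid in portions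
Reagents that add atoms: none
Why: Hayashi–Miyaura asymmetric 1,4-addition; transmetallation gives a phenyl complex of monovalent rhodium, which adds across C3=C4, and water protonates the resulting enolate; the chiral bisphosphine selects the alkene face, and by analogy with simpler coumarins the (R) ligand should give 4R, the centre that becomes the benzylic R centre of the target with unchanged priorities.

Step 8
Reactants: 11 (R)-5-methoxy-6-(3-methylbut-2-enyl)-4-phenyl-8-propanoyl-7-(triisopropylsilyloxy)chroman-2-one
Product: 13 allyl (R)-3-[2-ethoxy-6-methoxy-5-(3-methylbut-2-enyl)-3-propanoyl-4-(triisopropylsilyloxy)phenyl]-3-phenylpropanoate, via ring-opened phenol allyl ester 12 (not isolated)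
Conditions: NaH (1.1 equiv), CH2=CHCH2OH (3 equiv), THF, −20 °C; then EtI, DMF, rt
Reagents that add atoms: allyl alcohol, C=CCO; iodoethane, CCI
Why: alcoholysis of the aryl lactone by sodium allyloxide is fast at low temperature and gives the allyl ester and the O1 phenoxide, which is ethylated in the same flask (Williamson etherification); one equivalent of alkoxide is consumed at once by the lactone, which should spare the hindered silyl ether, and the benzylic centre is not acidic and is untouched.

Step 9
Reactants: 13 allyl (R)-3-[2-ethoxy-6-methoxy-5-(3-methylbut-2-enyl)-3-propanoyl-4-(triisopropylsilyloxy)phenyl]-3-phenylpropanoate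
Product: 15 allyl (R)-3-[3-(2-diazopropanoyl)-2-ethoxy-6-methoxy-5-(3-methylbut-2-enyl)-4-(triisopropylsilyloxy)phenyl]-3-phenylpropanoate, via trifluoroacetylated diketone 14 (not isolated)
Conditions: LiN(SiMe3)2 (1.1 equiv), THF, −78 °C; CF3CO2CH2CF3; then 4-AcNHC6H4SO2N3, Et3N, H2O, MeCN, rt
Reagents that add atoms: 4-acetamidobenzenesulfonyl azide, CC(=O)Nc1ccc(cc1)S(=O)(=O)N=[N+]=[N-]; 2,2,2-trifluoroethyl trifluoroacetate, O=C(OCC(F)(F)F)C(F)(F)F (its acyl group stays in 14 only)
Why: detrifluoroacetylative diazo transfer; the ketone, more acidic than the ester, is enolised and C-trifluoroacetylated, and the activated diketone takes up the diazo group from the sulfonyl azide and loses the trifluoroacetyl group as the N-acyl sulfonamide; the silyl ether on O5 can neither migrate as an acyl group nor close onto the trifluoroacetyl carbonyl.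

Step 10
Reactants: 15 allyl (R)-3-[3-(2-diazopropanoyl)-2-ethoxy-6-methoxy-5-(3-methylbut-2-enyl)-4-(triisopropylsilyloxy)phenyl]-3-phenylpropanoate
Product: 16 allyl (R)-3-[(2S,3R)-7-methoxy-2,3-dimethyl-6-(3-methylbut-2-enyl)-4-oxo-5-(triisopropylsilyloxy)chroman-8-yl]-3-phenylpropanoate
Conditions: Rh2(S-PTTL)4 (PTTL = N-phthaloyl-tert-leucinate; 1 mol %), toluene, −20 °C, slow addition of 15
Reagents that add atoms: none
Why: Rh2(S-PTTL)4 expels N2 from 15 to give an electrophilic carbenoid of divalent rhodium at C3, and the ether oxygen on C8a stabilises the positive charge that builds at its O–CH2 carbon, so hydride-like transfer of one methylene hydrogen to C3 and C2–C3 bond formation occur in one three-centre event as the metal leaves. The closest known reaction type is the dirhodium-carboxylate-catalysed intramolecular C–H insertion of 2-alkoxyaryl alpha-diazo ketones to chroman-4-ones. The pyranone ring closes by 1,6-insertion through C3, C4, C4a, C8a, O1 and C2, the only ring size open to the carbenoid because the arene holds carbene and ether ortho to each other. C2 becomes stereogenic through the choice between the two diastereotopic O–CH2 hydrogens, and that choice is made by the chiral pocket of the four phthalimido-tert-leucinate ligands. C3 is set in the same event on the face where the hydrogen arrives, and the cis relation of the methyl groups follows from an insertion geometry in which the C2 methyl points away from the ligand wall; because the product forms under neutral aprotic conditions it is not equilibrated to trans. Chemoselectivity is secured by the substrate: O5 carries a silyl group with no C–H next to oxygen and a shielded oxygen, the prenyl group, side chain and methoxy group are meta or para to the carbenoid and cannot reach it, and the C3 methyl offers only primary hydrogens for 1,2-shift. The bulky carboxylate catalyst, low temperature and slow addition are chosen to disfavour 1,2-hydride shift, oxonium ylide formation at the ethoxy oxygen and carbene dimerisation. The R benzylic centre on C8 lies next to the reacting ethoxy group and may reinforce or oppose the catalyst, so the matched catalyst enantiomer has to be identified.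

Step 11
Reactants: 16 allyl (R)-3-[(2S,3R)-7-methoxy-2,3-dimethyl-6-(3-methylbut-2-enyl)-4-oxo-5-(triisopropylsilyloxy)chroman-8-yl]-3-phenylpropanoate
Product: 17 (R)-3-[(2S,3R)-7-methoxy-2,3-dimethyl-6-(3-methylbut-2-enyl)-4-oxo-5-(triisopropylsilyloxy)chroman-8-yl]-3-phenylpropanoic acid
Conditions: Pd(PPh3)4 (5 mol %), PhNHMe (5 equiv), THF, rt
Reagents that add atoms: none
Why: Tsuji–Trost deallylation; zerovalent palladium ionises the allyl ester and the weakly basic aniline captures the allyl group, so the acid is freed at room temperature with no hydroxide near C3; the prenyl group is not an allylic ester and does not ionise.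

Step 12
Reactants: 17 (R)-3-[(2S,3R)-7-methoxy-2,3-dimethyl-6-(3-methylbut-2-enyl)-4-oxo-5-(triisopropylsilyloxy)chroman-8-yl]-3-phenylpropanoic acid
Product: 18 (R)-3-[(2S,3R)-5-hydroxy-7-methoxy-2,3-dimethyl-6-(3-methylbut-2-enyl)-4-oxochroman-8-yl]-3-phenylpropanoic acid
Conditions: Bu4NF, AcOH (1:1), THF, 0 °C → rt; pH 4 buffer work-up
Reagents that add atoms: none
Why: fluoride-induced cleavage of an aryl silyl ether next to a carbonyl; acetic acid and the substrate acid keep the medium near neutral, so the phenoxide is protonated as it forms and neither epimerisation at C3 nor addition of O5 to the prenyl alkene is expected.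

## Compound list

1 | 5,7-dihydroxycoumarin | O=C1C=Cc2c(O)cc(O)cc2O1 | starting material
2 | propanoyl chloride | CCC(Cl)=O | starting material
3 | 5,7-dihydroxy-8-propanoylcoumarin | O=C1C=Cc2c(O)cc(O)c(C(=O)CC)c2O1 | intermediate
4 | 2-methylbut-3-en-2-ol | CC(C)(O)C=C | starting material
5 | tert-butyl 2-methylbut-3-en-2-yl carbonate | C=CC(C)(C)OC(=O)OC(C)(C)C | intermediate
6 | 7-hydroxy-5-(2-methylbut-3-en-2-yloxy)-8-propanoylcoumarin | O=C1C=Cc2c(OC(C)(C)C=C)cc(O)c(C(=O)CC)c2O1 | intermediate
7 | 5,7-dihydroxy-6-(3-methylbut-2-enyl)-8-propanoylcoumarin | O=C1C=Cc2c(O)c(CC=C(C)C)c(O)c(C(=O)CC)c2O1 | intermediate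
8 | 7-hydroxy-5-methoxy-6-(3-methylbut-2-enyl)-8-propanoylcoumarin | O=C1C=Cc2c(OC)c(CC=C(C)C)c(O)c(C(=O)CC)c2O1 | intermediate
9 | 5-methoxy-6-(3-methylbut-2-enyl)-8-propanoyl-7-(triisopropylsilyloxy)coumarin | O=C1C=Cc2c(OC)c(CC=C(C)C)c(O[Si](C(C)C)(C(C)C)C(C)C)c(C(=O)CC)c2O1 | intermediate
10 | phenylboronic acid | OB(O)c1ccccc1 | starting material
11 | (R)-5-methoxy-6-(3-methylbut-2-enyl)-4-phenyl-8-propanoyl-7-(triisopropylsilyloxy)chroman-2-one | O=C1C[C@H](c3ccccc3)c2c(OC)c(CC=C(C)C)c(O[Si](C(C)C)(C(C)C)C(C)C)c(C(=O)CC)c2O1 | intermediate
12 | allyl (R)-3-[2-hydroxy-6-methoxy-5-(3-methylbut-2-enyl)-3-propanoyl-4-(triisopropylsilyloxy)phenyl]-3-phenylpropanoate (present as its sodium phenoxide) | COc1c(CC=C(C)C)c(O[Si](C(C)C)(C(C)C)C(C)C)c(C(=O)CC)c(O)c1[C@H](CC(=O)OCC=C)c1ccccc1 | intermediate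
13 | allyl (R)-3-[2-ethoxy-6-methoxy-5-(3-methylbut-2-enyl)-3-propanoyl-4-(triisopropylsilyloxy)phenyl]-3-phenylpropanoate | COc1c(CC=C(C)C)c(O[Si](C(C)C)(C(C)C)C(C)C)c(C(=O)CC)c(OCC)c1[C@H](CC(=O)OCC=C)c1ccccc1 | intermediate
14 | allyl (3R)-3-[2-ethoxy-6-methoxy-5-(3-methylbut-2-enyl)-3-(4,4,4-trifluoro-2-methyl-3-oxobutanoyl)-4-(triisopropylsilyloxy)phenyl]-3-phenylpropanoate (both epimers at the diketone carbon) | COc1c(CC=C(C)C)c(O[Si](C(C)C)(C(C)C)C(C)C)c(C(=O)C(C)C(=O)C(F)(F)F)c(OCC)c1[C@H](CC(=O)OCC=C)c1ccccc1 | intermediate
15 | allyl (R)-3-[3-(2-diazopropanoyl)-2-ethoxy-6-methoxy-5-(3-methylbut-2-enyl)-4-(triisopropylsilyloxy)phenyl]-3-phenylpropanoate | COc1c(CC=C(C)C)c(O[Si](C(C)C)(C(C)C)C(C)C)c(C(=O)C(C)=[N+]=[N-])c(OCC)c1[C@H](CC(=O)OCC=C)c1ccccc1 | intermediate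
16 | allyl (R)-3-[(2S,3R)-7-methoxy-2,3-dimethyl-6-(3-methylbut-2-enyl)-4-oxo-5-(triisopropylsilyloxy)chroman-8-yl]-3-phenylpropanoate | COc1c(CC=C(C)C)c(O[Si](C(C)C)(C(C)C)C(C)C)c2c(c1[C@H](CC(=O)OCC=C)c1ccccc1)O[C@@H](C)[C@@H](C)C2=O | intermediate
17 | (R)-3-[(2S,3R)-7-methoxy-2,3-dimethyl-6-(3-methylbut-2-enyl)-4-oxo-5-(triisopropylsilyloxy)chroman-8-yl]-3-phenylpropanoic acid | COc1c(CC=C(C)C)c(O[Si](C(C)C)(C(C)C)C(C)C)c2c(c1[C@H](CC(=O)O)c1ccccc1)O[C@@H](C)[C@@H](C)C2=O | intermediate
18 | (R)-3-[(2S,3R)-5-hydroxy-7-methoxy-2,3-dimethyl-6-(3-methylbut-2-enyl)-4-oxochroman-8-yl]-3-phenylpropanoic acid | COc1c(CC=C(C)C)c(O)c2c(c1[C@H](CC(=O)O)c1ccccc1)O[C@@H](C)[C@@H](C)C2=O | target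

## Step count and least certain steps

Total: 12 steps. Longest linear sequence: 11 steps (1 to 18 through steps 1 and 3–12); step 2 is a one-step side branch.

Step 10 (key step). Most likely to go wrong: 1,2-hydride shift from the C3 methyl or oxonium ylide formation at the ethoxy oxygen may compete with insertion, and the catalyst may give poor discrimination between the diastereotopic hydrogens or between cis and trans, especially if the benzylic centre on C8 opposes it. Fallback: it sets out from 12, which would be isolated by acidifying the alkoxide opening of 11 before any iodoethane is added. An E-selective boron enolate ((c-C6H11)2BCl, Et3N, the phenol carried as its borinate) would be added to acetaldehyde to give the anti aldol allyl (R)-3-[2-hydroxy-3-[(2R,3R)-3-hydroxy-2-methylbutanoyl]-6-methoxy-5-(3-methylbut-2-enyl)-4-(triisopropylsilyloxy)phenyl]-3-phenylpropanoate F1; the other anti isomer would be removed by chromatography or suppressed with a chiral boron reagent. A Mitsunobu closure (PPh3, DIAD, THF, 0 °C) would then let the O1 phenol displace the activated carbinol with inversion, which turns the anti aldol into the cis ring, and the route is rejoined at 16.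

Step 7. Most likely to go wrong: slow carbometallation of a coumarin that is electron-rich and crowded at C4 by the C5 methoxy group, so that protodeboronation of the boronic acid wins. Fallback: it sets out from 9. Oxidative Heck arylation at C4 with 10 (Pd(OAc)2, 1,10-phenanthroline, O2, DMF, divalent palladium) would give 5-methoxy-6-(3-methylbut-2-enyl)-4-phenyl-8-propanoyl-7-(triisopropylsilyloxy)coumarin F2, and copper hydride asymmetric 1,4-reduction (Cu(OAc)2, DTBM-SEGPHOS of the configuration that gives 4R, (EtO)2MeSiH, t-BuOH, toluene) would set the benzylic centre by hydride delivery and rejoin the route at 11.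

Step 8. Most likely to go wrong: loss of the silyl group to alkoxide, after which O1 and O5 are ethylated without selectivity, or return of the phenoxide to the lactone before it is alkylated. Fallback: it sets out from 8 and swaps the protecting group only after O1 is ethylated.
- The chelated phenol would be protected (MeOCH2Cl, NaH, DMF) as 5-methoxy-7-(methoxymethoxy)-6-(3-methylbut-2-enyl)-8-propanoylcoumarin F3.
- Phenylation as in step 7 would give (R)-5-methoxy-7-(methoxymethoxy)-6-(3-methylbut-2-enyl)-4-phenyl-8-propanoylchroman-2-one F4.
- Opening and ethylation as in step 8 would give allyl (R)-3-[2-ethoxy-6-methoxy-4-(methoxymethoxy)-5-(3-methylbut-2-enyl)-3-propanoylphenyl]-3-phenylpropanoate F5.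
- Dilute HCl in methanol at room temperature would release allyl (R)-3-[2-ethoxy-4-hydroxy-6-methoxy-5-(3-methylbut-2-enyl)-3-propanoylphenyl]-3-phenylpropanoate F6.
- Silylation as in step 6 would rejoin the route at 13.

Step 9. Most likely to go wrong: incomplete C-acylation of a hindered, alpha-substituted enolate, competing enolisation of the ester, or migration of the silyl group from O5 to the enolate oxygen. Fallback: it sets out from 13 and forms the diazo group by elimination from a hydrazone instead of by diazo transfer.
- Hydroxylation of the potassium enolate (KN(SiMe3)2, then 2-(phenylsulfonyl)-3-phenyloxaziridine) would give allyl (3R)-3-[2-ethoxy-3-(2-hydroxypropanoyl)-6-methoxy-5-(3-methylbut-2-enyl)-4-(triisopropylsilyloxy)phenyl]-3-phenylpropanoate F7.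
- Oxidation with Dess–Martin periodinane would give allyl (R)-3-[2-ethoxy-6-methoxy-5-(3-methylbut-2-enyl)-3-(2-oxopropanoyl)-4-(triisopropylsilyloxy)phenyl]-3-phenylpropanoate F8.
- Condensation with tosylhydrazide at the unhindered outer carbonyl would give allyl (R)-3-[2-ethoxy-6-methoxy-5-(3-methylbut-2-enyl)-3-[2-(tosylhydrazono)propanoyl]-4-(triisopropylsilyloxy)phenyl]-3-phenylpropanoate F9.
- Treatment with Et3N in CH2Cl2 would expel sulfinate (Bamford–Stevens-type elimination) and rejoin the route at 15.

## Further compounds

F1 | step 10 | allyl (R)-3-[2-hydroxy-3-[(2R,3R)-3-hydroxy-2-methylbutanoyl]-6-methoxy-5-(3-methylbut-2-enyl)-4-(triisopropylsilyloxy)phenyl]-3-phenylpropanoate | COc1c(CC=C(C)C)c(O[Si](C(C)C)(C(C)C)C(C)C)c(C(=O)[C@H](C)[C@@H](C)O)c(O)c1[C@H](CC(=O)OCC=C)c1ccccc1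
F2 | step 7 | 5-methoxy-6-(3-methylbut-2-enyl)-4-phenyl-8-propanoyl-7-(triisopropylsilyloxy)coumarin | O=C1C=C(c3ccccc3)c2c(OC)c(CC=C(C)C)c(O[Si](C(C)C)(C(C)C)C(C)C)c(C(=O)CC)c2O1
F3 | step 8 | 5-methoxy-7-(methoxymethoxy)-6-(3-methylbut-2-enyl)-8-propanoylcoumarin | O=C1C=Cc2c(OC)c(CC=C(C)C)c(OCOC)c(C(=O)CC)c2O1
F4 | step 8 | (R)-5-methoxy-7-(methoxymethoxy)-6-(3-methylbut-2-enyl)-4-phenyl-8-propanoylchroman-2-one | O=C1C[C@H](c3ccccc3)c2c(OC)c(CC=C(C)C)c(OCOC)c(C(=O)CC)c2O1
F5 | step 8 | allyl (R)-3-[2-ethoxy-6-methoxy-4-(methoxymethoxy)-5-(3-methylbut-2-enyl)-3-propanoylphenyl]-3-phenylpropanoate | COc1c(CC=C(C)C)c(OCOC)c(C(=O)CC)c(OCC)c1[C@H](CC(=O)OCC=C)c1ccccc1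
F6 | step 8 | allyl (R)-3-[2-ethoxy-4-hydroxy-6-methoxy-5-(3-methylbut-2-enyl)-3-propanoylphenyl]-3-phenylpropanoate | COc1c(CC=C(C)C)c(O)c(C(=O)CC)c(OCC)c1[C@H](CC(=O)OCC=C)c1ccccc1
F7 | step 9 | allyl (3R)-3-[2-ethoxy-3-(2-hydroxypropanoyl)-6-methoxy-5-(3-methylbut-2-enyl)-4-(triisopropylsilyloxy)phenyl]-3-phenylpropanoate (both carbinol epimers) | COc1c(CC=C(C)C)c(O[Si](C(C)C)(C(C)C)C(C)C)c(C(=O)C(C)O)c(OCC)c1[C@H](CC(=O)OCC=C)c1ccccc1
F8 | step 9 | allyl (R)-3-[2-ethoxy-6-methoxy-5-(3-methylbut-2-enyl)-3-(2-oxopropanoyl)-4-(triisopropylsilyloxy)phenyl]-3-phenylpropanoate | COc1c(CC=C(C)C)c(O[Si](C(C)C)(C(C)C)C(C)C)c(C(=O)C(C)=O)c(OCC)c1[C@H](CC(=O)OCC=C)c1ccccc1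
F9 | step 9 | allyl (R)-3-[2-ethoxy-6-methoxy-5-(3-methylbut-2-enyl)-3-[2-(tosylhydrazono)propanoyl]-4-(triisopropylsilyloxy)phenyl]-3-phenylpropanoate | COc1c(CC=C(C)C)c(O[Si](C(C)C)(C(C)C)C(C)C)c(C(=O)C(C)=NNS(=O)(=O)c2ccc(C)cc2)c(OCC)c1[C@H](CC(=O)OCC=C)c1ccccc1
A1 | alternative 1 | 2-[(R)-3-(tert-butyldimethylsilyloxy)-1-phenylpropyl]-5-ethoxy-6-(3-methylbut-2-enyl)-3-(triisopropylsilyloxy)phenol | Oc1c(CC=C(C)C)c(OCC)cc(O[Si](C(C)C)(C(C)C)C(C)C)c1[C@H](CCO[Si](C)(C)C(C)(C)C)c1ccccc1
A2 | alternative 1 | 3-ethoxy-4-(3-methylbut-2-enyl)cyclobut-2-en-1-one | CCOC1=CC(=O)C1CC=C(C)C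
A3 | alternative 1 | (R)-tert-butyldimethyl{[3-phenyl-5-(triisopropylsilyloxy)pent-4-yn-1-yl]oxy}silane | CC(C)[Si](C(C)C)(C(C)C)OC#C[C@H](CCO[Si](C)(C)C(C)(C)C)c1ccccc1
A4 | alternative 2 | methyl (R)-3-[5-(benzyloxy)-7-methoxy-2,3-dimethyl-4-oxo-4H-chromen-8-yl]-3-phenylpropanoate | COc1cc(OCc3ccccc3)c2c(c1[C@H](CC(=O)OC)c1ccccc1)OC(C)=C(C)C2=O
A5 | alternative 2 | methyl (R)-3-[4-(benzyloxy)-6-methoxy-2-(trifluoromethylsulfonyloxy)-3-(trimethylsilyl)phenyl]-3-phenylpropanoate | COc1cc(OCc3ccccc3)c([Si](C)(C)C)c(OS(=O)(=O)C(F)(F)F)c1[C@H](CC(=O)OC)c1ccccc1
A6 | alternative 2 | (E)-3-methoxy-2-methylbut-2-enoic acid | CO/C(C)=C(\C)C(=O)O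
A7 | alternative 3 | methyl (R)-3-[(2S,3R)-7-methoxy-5-(methoxymethoxy)-2,3-dimethyl-6-(3-methylbut-2-enyl)-4-oxochroman-8-yl]-3-phenylpropanoate | COc1c(CC=C(C)C)c(OCOC)c2c(c1[C@H](CC(=O)OC)c1ccccc1)O[C@@H](C)[C@@H](C)C2=O
A8 | alternative 3 | methyl (R)-3-[3-iodo-6-methoxy-4-(methoxymethoxy)-2-{[(2S,3R)-4-[methoxy(methyl)amino]-3-methyl-4-oxobutan-2-yl]oxy}-5-(3-methylbut-2-enyl)phenyl]-3-phenylpropanoate | COc1c(CC=C(C)C)c(OCOC)c(I)c(O[C@@H](C)[C@@H](C)C(=O)N(C)OC)c1[C@H](CC(=O)OC)c1ccccc1
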